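## Retrosynthetic overview

1. Target 19 comes from primary allylic alcohol 18 by Dess–Martin oxidation; the angelate comes from Yamaguchi esterification of (R)-carbinol 15, which is made by asymmetric transfer hydrogenation of a 5-acetyl group after the C3 acetate is in place.
2. The only ring that is built, the dihydrofuran, comes from an intramolecular Mitsunobu etherification of phenol 10 with inversion at C2, which turns an anti-configured diol into the 2,3-cis ring.
3. The C(=CH2)CH2OH unit comes from Wittig methylenation of a 1,3-dioxan-5-one; the 5-acetyl group comes from Stille coupling of an aryl bromide.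
4. The key C2–C3 bond comes from an (R)-proline-catalysed intermolecular anti-aldol between 2-(allyloxy)-5-bromobenzaldehyde 2 and dihydroxyacetone acetonide 3, which sets both ring stereocentres.
5. Ring order: the benzene ring is bought, the dioxane ring is only a temporary acetonide, and the dihydrofuran ring is closed at step 8.

Assumption: CIP analysis of the SMILES gives (2R,3R) (2,3-cis) in the dihydrobenzofuran, (R) at the side-chain carbinol and a (Z)-angelate; compounds 3 and 16 are bought as catalogue chemicals.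

## Route

Step 1
Reactants: 1 5-bromo-2-hydroxybenzaldehyde
Product: 2 2-(allyloxy)-5-bromobenzaldehyde
Conditions: allyl bromide, K2CO3, DMF, rt
Reagents that add atoms: allyl bromide, C=CCBr
Why: Williamson ether synthesis (SN2 of the phenoxide on allyl bromide) masks the phenol with a group that is later removed under neutral conditions.

Step 2
Reactants: 2 2-(allyloxy)-5-bromobenzaldehyde; 3 2,2-dimethyl-1,3-dioxan-5-one
Product: 4 (4R)-4-[(R)-[2-(allyloxy)-5-bromophenyl](hydroxy)methyl]-2,2-dimethyl-1,3-dioxan-5-one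
Conditions: 3 (2 equiv), (R)-proline (30 mol %), DMF, 4 °C, 5 d; chromatography
Reagents that add atoms: none
Why: Proline-catalysed direct intermolecular aldol reaction in which the enamine of 3 adds through the hydrogen-bonded Houk–List transition state to the Si face of the aldehyde, giving the anti aldol with C1' as (R) (the future C3) and C4 as (R) (the future C2 before inversion).

Step 3
Reactants: 4 (4R)-4-[(R)-[2-(allyloxy)-5-bromophenyl](hydroxy)methyl]-2,2-dimethyl-1,3-dioxan-5-one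
Product: 5 (4R)-4-[(R)-[2-(allyloxy)-5-bromophenyl][(tert-butyldimethylsilyl)oxy]methyl]-2,2-dimethyl-1,3-dioxan-5-one
Conditions: TBSOTf, 2,6-lutidine, CH2Cl2, −78 → 0 °C
Reagents that add atoms: tert-butyldimethylsilyl trifluoromethanesulfonate, CC(C)(C)[Si](C)(C)OS(=O)(=O)C(F)(F)F
Why: Silyl ether formation at low temperature caps the β-hydroxy ketone so that retro-aldol cleavage cannot occur in the next step.

Step 4
Reactants: 5 (4R)-4-[(R)-[2-(allyloxy)-5-bromophenyl][(tert-butyldimethylsilyl)oxy]methyl]-2,2-dimethyl-1,3-dioxan-5-one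
Product: 6 (4S)-4-[(R)-[2-(allyloxy)-5-bromophenyl][(tert-butyldimethylsilyl)oxy]methyl]-2,2-dimethyl-5-methylidene-1,3-dioxane
Conditions: Ph3PCH3Br (2.0 equiv), KOtBu (1.8 equiv), THF, 0 °C; then 5, −78 → 0 °C
Reagents that add atoms: methyltriphenylphosphonium bromide, C[P+](c1ccccc1)(c1ccccc1)c1ccccc1.[Br-]
Why: Wittig methylenation of the electrophilic dioxygenated ketone is fast at low temperature, so C4 is not epimerised (its descriptor changes from R to S only through CIP priorities).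

Step 5
Reactants: 6 (4S)-4-[(R)-[2-(allyloxy)-5-bromophenyl][(tert-butyldimethylsilyl)oxy]methyl]-2,2-dimethyl-5-methylidene-1,3-dioxane
Product: 8 1-{4-(allyloxy)-3-[(1R,2S)-1-[(tert-butyldimethylsilyl)oxy]-2-hydroxy-3-(hydroxymethyl)but-3-en-1-yl]phenyl}ethan-1-one, via aryl enol ether 7 (not isolated)
Conditions: tributyl(1-ethoxyvinyl)stannane, Pd(PPh3)4 (5 mol %), toluene, 100 °C; then pyridinium p-toluenesulfonate, MeOH/H2O (9:1), 45 °C
Reagents that add atoms: tributyl(1-ethoxyvinyl)stannane, CCCC[Sn](CCCC)(CCCC)C(=C)OCC; water, O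
Why: Stille coupling at the aryl bromide (oxidative addition to zerovalent palladium, transmetalation, reductive elimination) followed by mild acid hydrolysis of the enol ether and of the acetonide gives the methyl ketone and the free diol, while the secondary silyl ether and the allyl aryl ether survive.

Step 6
Reactants: 8 1-{4-(allyloxy)-3-[(1R,2S)-1-[(tert-butyldimethylsilyl)oxy]-2-hydroxy-3-(hydroxymethyl)but-3-en-1-yl]phenyl}ethan-1-one
Product: 9 1-{4-(allyloxy)-3-[(1R,2S)-1-[(tert-butyldimethylsilyl)oxy]-3-{[(tert-butyldimethylsilyl)oxy]methyl}-2-hydroxybut-3-en-1-yl]phenyl}ethan-1-one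
Conditions: TBSCl (1.05 equiv), imidazole, CH2Cl2, −20 → 0 °C
Reagents that add atoms: tert-butyldimethylsilyl chloride, CC(C)(C)[Si](C)(C)Cl
Why: Selective silylation of the unhindered primary allylic alcohol leaves the hindered secondary C2 alcohol as the only free alcohol for the ring closure.

Step 7
Reactants: 9 1-{4-(allyloxy)-3-[(1R,2S)-1-[(tert-butyldimethylsilyl)oxy]-3-{[(tert-butyldimethylsilyl)oxy]methyl}-2-hydroxybut-3-en-1-yl]phenyl}ethan-1-one
Product: 10 1-{3-[(1R,2S)-1-[(tert-butyldimethylsilyl)oxy]-3-{[(tert-butyldimethylsilyl)oxy]methyl}-2-hydroxybut-3-en-1-yl]-4-hydroxyphenyl}ethan-1-one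
Conditions: Pd(PPh3)4 (3 mol %), morpholine, THF, rt
Reagents that add atoms: none
Why: Tsuji–Trost deallylation, in which zerovalent palladium ionises the allyl ether of the acidic p-acylphenol and morpholine traps the π-allyl fragment, leaves the silyl ethers, the ketone and the allylic alcohol untouched.

Step 8
Reactants: 10 1-{3-[(1R,2S)-1-[(tert-butyldimethylsilyl)oxy]-3-{[(tert-butyldimethylsilyl)oxy]methyl}-2-hydroxybut-3-en-1-yl]-4-hydroxyphenyl}ethan-1-one
Product: 11 1-[(2R,3R)-3-[(tert-butyldimethylsilyl)oxy]-2-{3-[(tert-butyldimethylsilyl)oxy]prop-1-en-2-yl}-2,3-dihydro-1-benzofuran-5-yl]ethan-1-one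
Conditions: PPh3, DIAD, THF (0.02 M), 0 °C → rt
Reagents that add atoms: none
Why: Intramolecular Mitsunobu etherification in which the phenoxide displaces the oxyphosphonium group at C2 in a 5-exo-tet SN2 with inversion (2S to 2R), placing the side chain cis to the C3 silyloxy group.

Step 9
Reactants: 11 1-[(2R,3R)-3-[(tert-butyldimethylsilyl)oxy]-2-{3-[(tert-butyldimethylsilyl)oxy]prop-1-en-2-yl}-2,3-dihydro-1-benzofuran-5-yl]ethan-1-one
Product: 12 1-[(2R,3R)-3-hydroxy-2-(3-hydroxyprop-1-en-2-yl)-2,3-dihydro-1-benzofuran-5-yl]ethan-1-one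
Conditions: Bu4NF, THF, 0 °C → rt; then H2O
Reagents that add atoms: none
Why: Fluoride-mediated desilylation removes both silyl ethers at a stage where no ester or enal is present, without touching either stereocentre.

Step 10
Reactants: 12 1-[(2R,3R)-3-hydroxy-2-(3-hydroxyprop-1-en-2-yl)-2,3-dihydro-1-benzofuran-5-yl]ethan-1-one
Product: 13 1-[(2R,3R)-2-{3-[(tert-butyldimethylsilyl)oxy]prop-1-en-2-yl}-3-hydroxy-2,3-dihydro-1-benzofuran-5-yl]ethan-1-one
Conditions: TBSCl (1.05 equiv), imidazole, CH2Cl2, −20 → 0 °C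
Reagents that add atoms: tert-butyldimethylsilyl chloride, CC(C)(C)[Si](C)(C)Cl
Why: Selective silylation of the primary allylic alcohol over the hindered secondary benzylic C3 alcohol differentiates the two hydroxyls.

Step 11
Reactants: 13 1-[(2R,3R)-2-{3-[(tert-butyldimethylsilyl)oxy]prop-1-en-2-yl}-3-hydroxy-2,3-dihydro-1-benzofuran-5-yl]ethan-1-one
Product: 14 (2R,3R)-5-acetyl-2-{3-[(tert-butyldimethylsilyl)oxy]prop-1-en-2-yl}-2,3-dihydro-1-benzofuran-3-yl acetate
Conditions: Ac2O, pyridine, 4-(dimethylamino)pyridine (cat.), CH2Cl2, 0 °C → rt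
Reagents that add atoms: acetic anhydride, CC(=O)OC(C)=O
Why: Nucleophile-catalysed O-acylation installs the C3 acetate on the only free hydroxyl with retention at C3.

Step 12
Reactants: 14 (2R,3R)-5-acetyl-2-{3-[(tert-butyldimethylsilyl)oxy]prop-1-en-2-yl}-2,3-dihydro-1-benzofuran-3-yl acetate
Product: 15 (2R,3R)-2-{3-[(tert-butyldimethylsilyl)oxy]prop-1-en-2-yl}-5-[(1R)-1-hydroxyethyl]-2,3-dihydro-1-benzofuran-3-yl acetate
Conditions: RuCl(p-cymene)[(R,R)-TsDPEN] (1 mol %), HCO2H/Et3N (5:2), EtOAc, 30 °C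
Reagents that add atoms: none
Why: Noyori asymmetric transfer hydrogenation with the (R,R)-TsDPEN ruthenium hydride reduces the aryl methyl ketone under catalyst control to the (R)-carbinol and leaves the alkene, acetate and silyl ether alone.

Step 13
Reactants: 15 (2R,3R)-2-{3-[(tert-butyldimethylsilyl)oxy]prop-1-en-2-yl}-5-[(1R)-1-hydroxyethyl]-2,3-dihydro-1-benzofuran-3-yl acetate; 16 angelic acid
Product: 17 (1R)-1-[(2R,3R)-3-acetoxy-2-{3-[(tert-butyldimethylsilyl)oxy]prop-1-en-2-yl}-2,3-dihydro-1-benzofuran-5-yl]ethyl (2Z)-2-methylbut-2-enoate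
Conditions: 16 (3 equiv), 2,4,6-trichlorobenzoyl chloride, Et3N, toluene, rt, 2 h; then 15, 80 °C
Reagents that add atoms: none
Why: Yamaguchi esterification through the mixed anhydride acylates the alcohol at oxygen, so the carbinol configuration is retained, and the absence of a nucleophilic catalyst keeps the (Z)-angelate from isomerising to the tiglate.

Step 14
Reactants: 17 (1R)-1-[(2R,3R)-3-acetoxy-2-{3-[(tert-butyldimethylsilyl)oxy]prop-1-en-2-yl}-2,3-dihydro-1-benzofuran-5-yl]ethyl (2Z)-2-methylbut-2-enoate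
Product: 18 (1R)-1-[(2R,3R)-3-acetoxy-2-(3-hydroxyprop-1-en-2-yl)-2,3-dihydro-1-benzofuran-5-yl]ethyl (2Z)-2-methylbut-2-enoate
Conditions: HF·pyridine, pyridine, THF, 0 °C → rt
Reagents that add atoms: none
Why: Buffered fluoride desilylation frees the primary allylic alcohol without base, so neither acetate elimination nor acyl migration is triggered.

Step 15
Reactants: 18 (1R)-1-[(2R,3R)-3-acetoxy-2-(3-hydroxyprop-1-en-2-yl)-2,3-dihydro-1-benzofuran-5-yl]ethyl (2Z)-2-methylbut-2-enoate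
Product: 19 (1R)-1-[(2R,3R)-3-acetoxy-2-(3-oxoprop-1-en-2-yl)-2,3-dihydro-1-benzofuran-5-yl]ethyl (2Z)-2-methylbut-2-enoate
Conditions: Dess–Martin periodinane, pyridine, CH2Cl2, 0 °C → rt
Reagents that add atoms: none
Why: Dess–Martin oxidation converts the primary allylic alcohol into the 2-substituted acrolein under neutral buffered conditions that touch no stereocentre and neither ester.

## Compound list

1 | 5-bromo-2-hydroxybenzaldehyde | O=Cc1cc(Br)ccc1O | starting material
2 | 2-(allyloxy)-5-bromobenzaldehyde | C=CCOc1ccc(Br)cc1C=O | intermediate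
3 | 2,2-dimethyl-1,3-dioxan-5-one | CC1(C)OCC(=O)CO1 | starting material
4 | (4R)-4-[(R)-[2-(allyloxy)-5-bromophenyl](hydroxy)methyl]-2,2-dimethyl-1,3-dioxan-5-one | C=CCOc1ccc(Br)cc1[C@@H](O)[C@H]2OC(C)(C)OCC2=O | intermediate
5 | (4R)-4-[(R)-[2-(allyloxy)-5-bromophenyl][(tert-butyldimethylsilyl)oxy]methyl]-2,2-dimethyl-1,3-dioxan-5-one | C=CCOc1ccc(Br)cc1[C@@H](O[Si](C)(C)C(C)(C)C)[C@H]2OC(C)(C)OCC2=O | intermediate
6 | (4S)-4-[(R)-[2-(allyloxy)-5-bromophenyl][(tert-butyldimethylsilyl)oxy]methyl]-2,2-dimethyl-5-methylidene-1,3-dioxane | C=CCOc1ccc(Br)cc1[C@@H](O[Si](C)(C)C(C)(C)C)[C@H]2OC(C)(C)OCC2=C | intermediate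
7 | (4S)-4-[(R)-[2-(allyloxy)-5-(1-ethoxyvinyl)phenyl][(tert-butyldimethylsilyl)oxy]methyl]-2,2-dimethyl-5-methylidene-1,3-dioxane | C=CCOc1ccc(C(=C)OCC)cc1[C@@H](O[Si](C)(C)C(C)(C)C)[C@H]2OC(C)(C)OCC2=C | intermediate
8 | 1-{4-(allyloxy)-3-[(1R,2S)-1-[(tert-butyldimethylsilyl)oxy]-2-hydroxy-3-(hydroxymethyl)but-3-en-1-yl]phenyl}ethan-1-one | C=CCOc1ccc(C(C)=O)cc1[C@@H](O[Si](C)(C)C(C)(C)C)[C@@H](O)C(=C)CO | intermediate
9 | 1-{4-(allyloxy)-3-[(1R,2S)-1-[(tert-butyldimethylsilyl)oxy]-3-{[(tert-butyldimethylsilyl)oxy]methyl}-2-hydroxybut-3-en-1-yl]phenyl}ethan-1-one | C=CCOc1ccc(C(C)=O)cc1[C@@H](O[Si](C)(C)C(C)(C)C)[C@@H](O)C(=C)CO[Si](C)(C)C(C)(C)C | intermediate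
10 | 1-{3-[(1R,2S)-1-[(tert-butyldimethylsilyl)oxy]-3-{[(tert-butyldimethylsilyl)oxy]methyl}-2-hydroxybut-3-en-1-yl]-4-hydroxyphenyl}ethan-1-one | CC(=O)c1ccc(O)c(c1)[C@@H](O[Si](C)(C)C(C)(C)C)[C@@H](O)C(=C)CO[Si](C)(C)C(C)(C)C | intermediate
11 | 1-[(2R,3R)-3-[(tert-butyldimethylsilyl)oxy]-2-{3-[(tert-butyldimethylsilyl)oxy]prop-1-en-2-yl}-2,3-dihydro-1-benzofuran-5-yl]ethan-1-one | C=C(CO[Si](C)(C)C(C)(C)C)[C@H]1Oc2ccc(C(C)=O)cc2[C@H]1O[Si](C)(C)C(C)(C)C | intermediate
12 | 1-[(2R,3R)-3-hydroxy-2-(3-hydroxyprop-1-en-2-yl)-2,3-dihydro-1-benzofuran-5-yl]ethan-1-one | C=C(CO)[C@H]1Oc2ccc(C(C)=O)cc2[C@H]1O | intermediate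
13 | 1-[(2R,3R)-2-{3-[(tert-butyldimethylsilyl)oxy]prop-1-en-2-yl}-3-hydroxy-2,3-dihydro-1-benzofuran-5-yl]ethan-1-one | C=C(CO[Si](C)(C)C(C)(C)C)[C@H]1Oc2ccc(C(C)=O)cc2[C@H]1O | intermediate
14 | (2R,3R)-5-acetyl-2-{3-[(tert-butyldimethylsilyl)oxy]prop-1-en-2-yl}-2,3-dihydro-1-benzofuran-3-yl acetate | C=C(CO[Si](C)(C)C(C)(C)C)[C@H]1Oc2ccc(C(C)=O)cc2[C@H]1OC(C)=O | intermediate
15 | (2R,3R)-2-{3-[(tert-butyldimethylsilyl)oxy]prop-1-en-2-yl}-5-[(1R)-1-hydroxyethyl]-2,3-dihydro-1-benzofuran-3-yl acetate | C=C(CO[Si](C)(C)C(C)(C)C)[C@H]1Oc2ccc([C@@H](C)O)cc2[C@H]1OC(C)=O | intermediate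
16 | angelic acid, (2Z)-2-methylbut-2-enoic acid | C/C=C(/C)C(=O)O | starting material
17 | (1R)-1-[(2R,3R)-3-acetoxy-2-{3-[(tert-butyldimethylsilyl)oxy]prop-1-en-2-yl}-2,3-dihydro-1-benzofuran-5-yl]ethyl (2Z)-2-methylbut-2-enoate | C=C(CO[Si](C)(C)C(C)(C)C)[C@H]1Oc2ccc([C@@H](C)OC(=O)/C(C)=C\C)cc2[C@H]1OC(C)=O | intermediate
18 | (1R)-1-[(2R,3R)-3-acetoxy-2-(3-hydroxyprop-1-en-2-yl)-2,3-dihydro-1-benzofuran-5-yl]ethyl (2Z)-2-methylbut-2-enoate | C=C(CO)[C@H]1Oc2ccc([C@@H](C)OC(=O)/C(C)=C\C)cc2[C@H]1OC(C)=O | intermediate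
19 | (1R)-1-[(2R,3R)-3-acetoxy-2-(3-oxoprop-1-en-2-yl)-2,3-dihydro-1-benzofuran-5-yl]ethyl (2Z)-2-methylbut-2-enoate | C=C(C=O)[C@H]1Oc2ccc([C@@H](C)OC(=O)/C(C)=C\C)cc2[C@H]1OC(C)=O | target

## Step count and weak points

Total step count: 15.
Longest linear sequence: 15 steps (1 to 19; 3 and 16 enter as bought fragments).

The three steps most likely to fail:

**Step 2 (proline aldol).** An ortho-alkoxybenzaldehyde is only a moderately reactive acceptor, so conversion, the anti/syn ratio and the ee may fall short. The fallback replaces enamine catalysis by a stoichiometric auxiliary and sets out from 3. Compound 3 is condensed with (R)-1-amino-2-(methoxymethyl)pyrrolidine to give the RAMP hydrazone F1. F1 is deprotonated with t-BuLi in THF at −78 °C and the lithium aza-enolate is added to aldehyde 2 at −100 °C to give the anti aldol hydrazone F2. The auxiliary is then cleaved with saturated aqueous oxalic acid in ether, which spares the acetonide, and the route is rejoined at 4.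

**Step 8 (Mitsunobu ring closure).** The C2 carbinol is secondary, allylic and flanked by two branched carbons, so slow activation, SN2' attack or elimination may compete. The fallback uses a discrete sulfonate displacement and sets out from 10. The acidic phenol alone is silylated (TBSCl, imidazole, DMF, 0 °C) to give the phenol silyl ether F3. The C2 alcohol is then mesylated (MsCl, Et3N, CH2Cl2, −30 °C) to give the allylic mesylate F4. CsF in DMF removes the aryl silyl group and the phenoxide displaces the mesylate with inversion, rejoining the route at 11.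

**Step 13 (angeloylation).** Activated angelic acid can isomerise to the tiglate, and the electron-rich benzylic alcohol is hindered. The fallback builds the (Z)-alkene after the acylation and sets out from 15. Compound 15 is esterified with 2-(diphenoxyphosphoryl)propanoic acid (DCC, cat. 4-(dimethylamino)pyridine, CH2Cl2, 0 °C) to give the phosphonopropanoate F5. An Ando-type Z-selective Horner–Wadsworth–Emmons olefination with acetaldehyde (NaH, THF, −78 °C) then gives the angelate and rejoins the route at 17.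

## Further compounds

F1 | step 2 | (2R)-N-(2,2-dimethyl-1,3-dioxan-5-ylidene)-2-(methoxymethyl)pyrrolidin-1-amine | COC[C@H]1CCCN1N=C1COC(C)(C)OC1
F2 | step 2 | (R)-[2-(allyloxy)-5-bromophenyl]{(4S)-2,2-dimethyl-5-{[(2R)-2-(methoxymethyl)pyrrolidin-1-yl]imino}-1,3-dioxan-4-yl}methanol | C=CCOc1ccc(Br)cc1[C@@H](O)[C@H]1OC(C)(C)OCC1=NN1CCC[C@@H]1COC
F3 | step 8 | 1-{4-[(tert-butyldimethylsilyl)oxy]-3-[(1R,2S)-1-[(tert-butyldimethylsilyl)oxy]-3-{[(tert-butyldimethylsilyl)oxy]methyl}-2-hydroxybut-3-en-1-yl]phenyl}ethan-1-one | CC(=O)c1ccc(O[Si](C)(C)C(C)(C)C)c(c1)[C@@H](O[Si](C)(C)C(C)(C)C)[C@@H](O)C(=C)CO[Si](C)(C)C(C)(C)C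
F4 | step 8 | (1R,2S)-1-{5-acetyl-2-[(tert-butyldimethylsilyl)oxy]phenyl}-1-[(tert-butyldimethylsilyl)oxy]-3-{[(tert-butyldimethylsilyl)oxy]methyl}but-3-en-2-yl methanesulfonate | CC(=O)c1ccc(O[Si](C)(C)C(C)(C)C)c(c1)[C@@H](O[Si](C)(C)C(C)(C)C)[C@@H](OS(C)(=O)=O)C(=C)CO[Si](C)(C)C(C)(C)C
F5 | step 13 | (1R)-1-[(2R,3R)-3-acetoxy-2-{3-[(tert-butyldimethylsilyl)oxy]prop-1-en-2-yl}-2,3-dihydro-1-benzofuran-5-yl]ethyl 2-(diphenoxyphosphoryl)propanoate | C=C(CO[Si](C)(C)C(C)(C)C)[C@H]1Oc2ccc([C@@H](C)OC(=O)C(C)P(=O)(Oc3ccccc3)Oc3ccccc3)cc2[C@H]1OC(C)=O
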